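**Retrosynthetic overview**
1. Target 9 ⇒ oxa-6π electrocyclisation of ortho-quinone methide 8 ⇒ dehydrogenation of 3',5'-diprenyldavidigenin 7 at the 5'-prenyl/4'-OH pair. This is the biosynthetic prenylphenol-to-chromene oxidation, run last on the unprotected triphenol.
2. 7 ⇒ davidigenin 4 plus two dimethylallyl cation equivalents (double aromatic C-prenylation, mirroring the prenyltransferase steps).
3. 4 ⇒ resorcinol 1 + phloretic acid 2 (Friedel–Crafts acylation).
4. Ring order: both benzene rings are bought; the 2H-pyran ring is the only ring made and it is closed in the final step.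

Assumption: the target has no stereocentre and no stereogenic double bond, so it is achiral and no enantio- or diastereocontrol is needed.

**Route**

Step 1
Reactants: 1 resorcinol; 2 3-(4-hydroxyphenyl)propanoic acid (phloretic acid)
Product: 4 davidigenin [1-(2,4-dihydroxyphenyl)-3-(4-hydroxyphenyl)propan-1-one], via difluoroboron chelate 3 (not isolated)
Conditions: BF3·OEt2 (neat, 6 equiv), 85 °C, 2 h; then H2O–MeOH, 60 °C
Reagents that add atoms: none
Why: BF3-mediated Friedel–Crafts (Nencki-type) C-acylation of resorcinol by the free acid goes at C-4 (para to one hydroxyl, ortho to the other) and stops at mono-acylation because the ketone is held as the deactivated O,O-difluoroboron chelate 3, which the aqueous work-up hydrolyses; no stereocentre is created.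

Step 2
Reactants: 4 davidigenin
Product: 7 3',5'-diprenyldavidigenin [1-[2,4-dihydroxy-3,5-bis(3-methylbut-2-en-1-yl)phenyl]-3-(4-hydroxyphenyl)propan-1-one], via 5'-prenyldavidigenin 5 (not isolated), via 3'-prenyldavidigenin 6 (not isolated)
Conditions: 2-methylbut-3-en-2-ol (2.5 equiv, slow addition), BF3·OEt2 (0.3 equiv), 1,4-dioxane, 20 °C
Reagents that add atoms: 2-methylbut-3-en-2-ol, CC(C)(O)C=C
Why: Friedel–Crafts C-prenylation by the dimethylallyl cation released from the tertiary allylic alcohol (a chemical stand-in for the aromatic prenyltransferase and its diphosphate donor): the acylresorcinol ring is attacked at C-5' and C-3', each ortho/para to two oxygens and meta to the acyl group, in preference to the singly oxygenated ring B, the cation is captured at its unhindered primary end to give normal prenyl groups, both mono-adducts 5 and 6 funnel into 7, and no stereocentre is created.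

Step 3
Reactants: 7 3',5'-diprenyldavidigenin
Product: 9 1-[7-hydroxy-2,2-dimethyl-8-(3-methylbut-2-en-1-yl)-2H-chromen-6-yl]-3-(4-hydroxyphenyl)propan-1-one (target), via ortho-quinone methide 8 (not isolated)
Conditions: DDQ (1.05 equiv), dry PhMe–1,4-dioxane, 25→50 °C
Reagents that add atoms: none
Why: DDQ oxidative cyclisation of an ortho-prenylphenol (the laboratory version of the biosynthetic prenyl-to-chromene oxidation): hydride abstraction from the benzylic–allylic CH2 of the 5'-prenyl group and loss of the 4'-OH proton give (Z)-quinone methide 8, which closes by oxa-6π electrocyclisation; the free 4'-OH reacts and not the ketone-chelated 2'-OH, the 5'-prenyl group (one ortho neighbour) should align a benzylic C–H with the ring π system more easily than the 3'-prenyl group wedged between two oxygens, the plain benzylic CH2 next to ring B is much less hydridic at this temperature, and no stereocentre is created.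

**Compound list**
1 | resorcinol (benzene-1,3-diol) | Oc1cccc(O)c1 | starting material
2 | 3-(4-hydroxyphenyl)propanoic acid (phloretic acid) | OC(=O)CCc1ccc(O)cc1 | starting material
3 | O,O-difluoroboron chelate of davidigenin (BF2 bridging the 2'-phenoxide oxygen and the ketone oxygen in a six-membered ring) | Oc1ccc(CCC2=[O+][B-](F)(F)Oc3cc(O)ccc23)cc1 | intermediate
4 | davidigenin, 1-(2,4-dihydroxyphenyl)-3-(4-hydroxyphenyl)propan-1-one | O=C(CCc1ccc(O)cc1)c1ccc(O)cc1O | intermediate
5 | 5'-prenyldavidigenin, 1-[2,4-dihydroxy-5-(3-methylbut-2-en-1-yl)phenyl]-3-(4-hydroxyphenyl)propan-1-one | CC(C)=CCc1cc(C(=O)CCc2ccc(O)cc2)c(O)cc1O | intermediate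
6 | 3'-prenyldavidigenin, 1-[2,4-dihydroxy-3-(3-methylbut-2-en-1-yl)phenyl]-3-(4-hydroxyphenyl)propan-1-one | CC(C)=CCc1c(O)ccc(C(=O)CCc2ccc(O)cc2)c1O | intermediate
7 | 3',5'-diprenyldavidigenin, 1-[2,4-dihydroxy-3,5-bis(3-methylbut-2-en-1-yl)phenyl]-3-(4-hydroxyphenyl)propan-1-one | CC(C)=CCc1cc(C(=O)CCc2ccc(O)cc2)c(O)c(CC=C(C)C)c1O | intermediate
8 | ortho-quinone methide, (6Z)-3-hydroxy-4-[3-(4-hydroxyphenyl)propanoyl]-2-(3-methylbut-2-en-1-yl)-6-(3-methylbut-2-en-1-ylidene)cyclohexa-2,4-dien-1-one | CC(C)=C/C=C1/C=C(C(=O)CCc2ccc(O)cc2)C(O)=C(CC=C(C)C)C1=O | intermediate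
9 | 1-[7-hydroxy-2,2-dimethyl-8-(3-methylbut-2-en-1-yl)-2H-chromen-6-yl]-3-(4-hydroxyphenyl)propan-1-one (achiral) | CC(C)=CCc1c(O)c(C(=O)CCc2ccc(O)cc2)cc2c1OC(C)(C)C=C2 | target

**Totals**
Total step count: 3. Longest linear sequence: 3.

**Steps most likely to fail, with fallbacks**

1. Step 3 (most risky). DDQ could instead engage the 3'-prenyl group and give the angular 5-hydroxy-chromene isomer. The two benzylic positions are electronically almost equal, so the selectivity rests on the conformational argument and a mixture is possible. Excess oxidant could also close a second pyran ring or dehydrogenate the CH2CH2 bridge to the chalcone.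
Fallback (sets out from 4, comes back at 9): the pyran ring is closed while only one prenyl group is present. Davidigenin 4 is treated with 1.0 equiv of 2-methylbut-3-en-2-ol (BF3·OEt2, 1,4-dioxane) and the major mono-adduct 5 is isolated. DDQ in PhMe then converts 5, through the quinone methide (6Z)-3-hydroxy-4-[3-(4-hydroxyphenyl)propanoyl]-6-(3-methylbut-2-en-1-ylidene)cyclohexa-2,4-dien-1-one F1, into the linear chromene 1-(7-hydroxy-2,2-dimethyl-2H-chromen-6-yl)-3-(4-hydroxyphenyl)propan-1-one F2, the only chromene a single 5'-prenyl group can give. The second prenyl group is then placed on C-8 of F2, the one remaining position flanked by two oxygens, with 2-methylbut-3-en-2-ol and BF3·OEt2 (0.2 equiv) in 1,4-dioxane at 0 °C, giving 9. This costs one extra step.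

2. Step 2. The double prenylation is statistical: mono-adducts 5 and 6, ring-B prenylation and acid-closed chromans all compete. About 15–25% of 7 per pass is realistic, with the mono-adducts resubmitted.
Fallback (sets out from 1, comes back at 7): ring B is brought in only after the prenyl groups, so no second phenol ring competes. Resorcinol 1 is acetylated (AcOH, ZnCl2, 140 °C) to 2,4-dihydroxyacetophenone F3, which is also an article of commerce. F3 is bis-C-prenylated (2-methylbut-3-en-2-ol, BF3·OEt2, 1,4-dioxane) to 1-[2,4-dihydroxy-3,5-bis(3-methylbut-2-en-1-yl)phenyl]ethan-1-one F4. Claisen–Schmidt condensation of F4 with 4-hydroxybenzaldehyde (60% aq KOH, EtOH, 20 °C) gives the chalcone (E)-1-[2,4-dihydroxy-3,5-bis(3-methylbut-2-en-1-yl)phenyl]-3-(4-hydroxyphenyl)prop-2-en-1-one F5. Hydrogenation of F5 over RhCl(PPh3)3 (H2 1 atm, PhH–EtOH) reduces the disubstituted enone alkene and leaves the trisubstituted prenyl alkenes, giving 7.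

3. Step 1 (least risky). Possible problems are esterification or oligomerisation of the phenolic acid, some diacylation, and sluggish hydrolysis of chelate 3.
Fallback (sets out from 1, comes back at 4): a Hoesch reaction replaces the acid with a nitrile electrophile. Resorcinol 1 and 3-(4-hydroxyphenyl)propanenitrile with ZnCl2 and HCl gas in Et2O at 0 °C precipitate the ketiminium salt 1-(2,4-dihydroxyphenyl)-3-(4-hydroxyphenyl)propan-1-iminium chloride F6, which cannot be acylated a second time. Heating F6 in water hydrolyses it to 4.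

**Further compounds**
F1 | step 3 | (6Z)-3-hydroxy-4-[3-(4-hydroxyphenyl)propanoyl]-6-(3-methylbut-2-en-1-ylidene)cyclohexa-2,4-dien-1-one | CC(C)=C/C=C1/C=C(C(=O)CCc2ccc(O)cc2)C(O)=CC1=O
F2 | step 3 | 1-(7-hydroxy-2,2-dimethyl-2H-chromen-6-yl)-3-(4-hydroxyphenyl)propan-1-one | CC1(C)C=Cc2cc(C(=O)CCc3ccc(O)cc3)c(O)cc2O1
F3 | step 2 | 2,4-dihydroxyacetophenone | CC(=O)c1ccc(O)cc1O
F4 | step 2 | 1-[2,4-dihydroxy-3,5-bis(3-methylbut-2-en-1-yl)phenyl]ethan-1-one | CC(=O)c1cc(CC=C(C)C)c(O)c(CC=C(C)C)c1O
F5 | step 2 | (E)-1-[2,4-dihydroxy-3,5-bis(3-methylbut-2-en-1-yl)phenyl]-3-(4-hydroxyphenyl)prop-2-en-1-one | O=C(/C=C/c1ccc(O)cc1)c1cc(CC=C(C)C)c(O)c(CC=C(C)C)c1O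
F6 | step 1 | 1-(2,4-dihydroxyphenyl)-3-(4-hydroxyphenyl)propan-1-iminium chloride | [NH2+]=C(CCc1ccc(O)cc1)c1ccc(O)cc1O.[Cl-]
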